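**Retrosynthetic overview**
1. Target 17 ⇒ tricyclic 7β,8β-epoxy-9-ketone 12: angelate by SN2 opening at C-8, C-9 carbinol by hydroxyl-directed reduction, then isovaleroylation.
2. Key disconnection C-10–C-11 (cyclobutane and quaternary C-10): oxidative coupling of the two ketone enolates of the cis-fused bicyclic epoxy-diketone 10. Two α-carbons that are both nucleophilic are joined after one is oxidised to an α-keto radical (enolonium equivalent).
3. 10 ⇒ keto-aldehyde 8: seven-membered ring by aldol condensation (C-7=C-8), then convex-face epoxidation.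
4. 8 ⇒ car-3-en-5-one 2: C-4–C-10 by γ-addition of the carenone silyl dienol ether to a nitro-olefin (α-keto cation equivalent); C-6–C-7 by cyclopropane fragmentation and carbonylation. 2 comes from (+)-3-carene, which supplies the six-membered ring, the C-5 stereocentre and the gem-dimethyl group.
5. Ring order: six-membered ring (chiral pool) → seven-membered ring (step 5) → cyclobutane (step 7).

Assumptions: longipinane numbering is used for the tricycles (C-1 ketone, C-2=C-3, cyclobutane C-4/C-5/C-11/C-10, C-6 gem-dimethyl, C-7 to C-9 oxygenated); the side-chain methine that becomes quaternary C-10 in step 7 is carried as an epimer mixture and written without a stereodescriptor; 1, 4, 13 and 16 are bought.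

Step 1
Reactants: 1 (+)-3-carene
Product: 2 (1R,6S)-4,7,7-trimethylbicyclo[4.1.0]hept-3-en-2-one
Conditions: t-BuOOH (70% aq), CrO3 (5 mol %), CH2Cl2, 23 °C
Reagents that add atoms: tert-butyl hydroperoxide, CC(C)(C)OO
Why: Chromium-catalysed allylic oxidation attacks the ring CH2 next to the unsubstituted alkene carbon (as in the pinene-to-verbenone oxidation) and gives the β-methyl enone; both carene stereocentres are untouched.

Step 2
Reactants: 2 car-3-en-5-one
Product: 3 tert-butyldimethyl{[(1R,6S)-4,7,7-trimethylbicyclo[4.1.0]hepta-2,4-dien-2-yl]oxy}silane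
Conditions: TBSOTf, Et3N, CH2Cl2, 0 → 23 °C
Reagents that add atoms: tert-butyldimethylsilyl trifluoromethanesulfonate, CC(C)(C)[Si](C)(C)OS(=O)(=O)C(F)(F)F
Why: Soft enolisation; the α'-carbon is a cyclopropane CH that cannot enolise, so only the extended dienol ether forms, with the more substituted endocyclic isomer preferred.

Step 3
Reactants: 3 silyl dienol ether; 4 (E)-2-nitrobut-2-ene
Product: 6 (1R,5R,6S)-4,7,7-trimethyl-5-(3-oxobutan-2-yl)bicyclo[4.1.0]hept-3-en-2-one, via silyl nitronate 5 (not isolated)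
Conditions: SnCl4 (1 equiv), CH2Cl2, −78 °C; then 1 M aq HCl, THF, 0 → 23 °C
Reagents that add atoms: water, O
Why: Vinylogous Mukaiyama–Michael addition to a nitro-olefin (Yoshikoshi 1,4-dicarbonyl synthesis) at the γ-terminus, anti to the gem-dimethylcyclopropane, followed by Nef hydrolysis to the methyl ketone; C-4 is formed trans here and is corrected in step 5.

Step 4
Reactants: 6 cyclopropyl enone diketone
Product: 8 2-methyl-2-[(1R,2R)-3-methyl-5-oxo-2-(3-oxobutan-2-yl)cyclohex-3-en-1-yl]propanal, via tributylstannyl dienolate 7 (not isolated)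
Conditions: CO (80 atm), Bu3SnH (1.2 equiv), AIBN (cat.), C6H6, 80 °C; then H2O
Reagents that add atoms: carbon monoxide, [C-]#[O+]
Why: Proposed new method: the tin radical adds to the enone oxygen, the O-stannyl ketyl opens the cyclopropane bond that overlaps with the π system to give the tertiary C-6 radical, and this is trapped by CO and reduced by Bu3SnH to the aldehyde while C-5 keeps the carene configuration; the closest known reactions are O-stannyl ketyl cyclopropane fragmentation and radical formylation of tertiary alkyl bromides with CO and Bu3SnH.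

Step 5
Reactants: 8 keto-aldehyde
Product: 9 (1S,7R)-2,6,6,11-tetramethylbicyclo[5.4.0]undeca-4,10-diene-3,9-dione
Conditions: KOH (0.3 equiv), MeOH, 60 °C
Reagents that add atoms: none
Why: Intramolecular aldol condensation of the methyl ketone onto the non-enolisable aldehyde closes the cycloheptenone (other aldol adducts cannot dehydrate and revert), while equilibration through the extended dienolate epimerises C-4 to the cis-fused isomer, in which the C-4 substituent sits pseudo-axial to avoid A(1,2) strain with the C-3 methyl; residual trans isomer is recycled.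

Step 6
Reactants: 9 cis-fused dienedione
Product: 10 (1S,4S,5S,7R)-4,5-epoxy-2,6,6,11-tetramethylbicyclo[5.4.0]undec-10-ene-3,9-dione
Conditions: 30% aq H2O2, NaOH (0.2 equiv), MeOH, 0 °C
Reagents that add atoms: hydrogen peroxide, OO
Why: Weitz–Scheffer nucleophilic epoxidation; the β-monosubstituted enone of ring B reacts faster than the β,β-disubstituted enone of ring A, and attack on the convex face of the cis-fused bicycle (syn to both ring-fusion hydrogens) sets C-7 and C-8.

Step 7
Reactants: 10 epoxy-diketone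
Product: 12 (4R,5S,7S,8S,10R,11R)-7,8-epoxylongipin-2-ene-1,9-dione, via dilithium bis-enolate 11 (not isolated)
Conditions: LiN(i-Pr)2 (2.2 equiv), THF, −78 °C; then Fe(acac)3 (2.2 equiv), −78 → 0 °C
Reagents that add atoms: none
Why: Proposed new method: deprotonation at the only two kinetically acidic sites (C-11 methylene and C-10 methine) gives a bis-enolate in which C-10 is held pseudo-axial 1,3 to C-11, and single-electron oxidation by Fe(acac)3 turns one enolate into an α-keto radical that is captured by the other, forming the C-10–C-11 bond, the cyclobutane and quaternary C-10 with the configuration dictated by the cis ring fusion; the closest known reactions are intramolecular oxidative enolate heterocoupling to 1,4-diketones and oxidative cyclisation of diester dienolates to cyclobutanes.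

Step 8
Reactants: 12 tricyclic epoxy-dione; 13 angelic acid
Product: 14 (4R,5S,7S,8R,10R,11R)-7-hydroxy-1,9-dioxolongipin-2-en-8-yl (2Z)-2-methylbut-2-enoate
Conditions: 13 (3 equiv), Cs2CO3 (0.3 equiv), DMF, 50 °C
Reagents that add atoms: none
Why: SN2 opening of the α,β-epoxy ketone by carboxylate at the carbonyl-activated C-8 (C-7 is neopentyl and blocked) inverts C-8 to the 8α-angelate and leaves the 7β-hydroxyl.

Step 9
Reactants: 14 hydroxy keto angelate
Product: 15 (4R,5S,7S,8R,9S,10R,11R)-7,9-dihydroxy-1-oxolongipin-2-en-8-yl (2Z)-2-methylbut-2-enoate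
Conditions: Me4NBH(OAc)3, MeCN–AcOH, −30 °C
Reagents that add atoms: none
Why: Hydroxyl-directed reduction (Evans–Saksena type); hydride is delivered intramolecularly from the C-7 alkoxyborohydride and gives the 1,3-anti diol (9α-OH), and the reagent leaves the ring A enone and the ester alone.

Step 10
Reactants: 15 diol mono-angelate; 16 3-methylbutanoic anhydride
Product: 17 (4R,5S,7S,8R,9S,10R,11R)-7-hydroxy-9-(3-methylbutanoyloxy)-1-oxolongipin-2-en-8-yl (2Z)-2-methylbut-2-enoate
Conditions: 16 (1.2 equiv), Et3N, DMAP (cat.), CH2Cl2, 0 °C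
Reagents that add atoms: none
Why: DMAP-catalysed acylation of the C-9 hydroxyl, which is expected to be less shielded than the C-7 hydroxyl next to the gem-dimethyl group; no stereocentre is touched.

**Compound list**
1 | (+)-3-carene, (1S,6R)-3,7,7-trimethylbicyclo[4.1.0]hept-3-ene | CC1(C)[C@@H]2[C@H]1CC=C(C)C2 | starting material
2 | (1R,6S)-4,7,7-trimethylbicyclo[4.1.0]hept-3-en-2-one (car-3-en-5-one) | CC1(C)[C@@H]2[C@H]1C(=O)C=C(C)C2 | intermediate
3 | tert-butyldimethyl{[(1R,6S)-4,7,7-trimethylbicyclo[4.1.0]hepta-2,4-dien-2-yl]oxy}silane | CC1(C)[C@@H]2[C@H]1C(O[Si](C)(C)C(C)(C)C)=CC(C)=C2 | intermediate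
4 | (E)-2-nitrobut-2-ene | C/C=C(\C)[N+](=O)[O-] | starting material
5 | silyl nitronate: O-TBS aci-nitro ester of (1R,5R,6S)-4,7,7-trimethyl-5-(3-nitrobutan-2-yl)bicyclo[4.1.0]hept-3-en-2-one | CC1(C)[C@@H]2[C@H]1C(=O)C=C(C)[C@H]2C(C)C(C)=[N+]([O-])O[Si](C)(C)C(C)(C)C | intermediate
6 | (1R,5R,6S)-4,7,7-trimethyl-5-(3-oxobutan-2-yl)bicyclo[4.1.0]hept-3-en-2-one (side chain trans to the cyclopropane) | CC1(C)[C@@H]2[C@H]1C(=O)C=C(C)[C@H]2C(C)C(C)=O | intermediate
7 | tributylstannyl dienolate of 8 (O-SnBu3 on the ring ketone, C-6/C-1 enolate double bond) | O=CC(C)(C)[C@@H]1C=C(O[Sn](CCCC)(CCCC)CCCC)C=C(C)[C@H]1C(C)C(C)=O | intermediate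
8 | 2-methyl-2-[(1R,2R)-3-methyl-5-oxo-2-(3-oxobutan-2-yl)cyclohex-3-en-1-yl]propanal (ring substituents trans) | O=CC(C)(C)[C@@H]1CC(=O)C=C(C)[C@H]1C(C)C(C)=O | intermediate
9 | (1S,7R)-2,6,6,11-tetramethylbicyclo[5.4.0]undeca-4,10-diene-3,9-dione (cis-fused) | O=C1C=CC(C)(C)[C@@H]2CC(=O)C=C(C)[C@@H]2C1C | intermediate
10 | (1S,4S,5S,7R)-4,5-epoxy-2,6,6,11-tetramethylbicyclo[5.4.0]undec-10-ene-3,9-dione (epoxide syn to the ring-fusion hydrogens) | O=C1[C@H]3O[C@H]3C(C)(C)[C@@H]2CC(=O)C=C(C)[C@@H]2C1C | intermediate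
11 | dilithium bis-enolate of 10 (C-2/C-3 and C-8/C-9 enolates) | [Li+].[Li+].[O-]C=1[C@H]3O[C@H]3C(C)(C)[C@@H]2C=C([O-])C=C(C)[C@@H]2C=1C | intermediate
12 | (4R,5S,7S,8S,10R,11R)-7,8-epoxylongipin-2-ene-1,9-dione | O=C1[C@H]4O[C@H]4C(C)(C)[C@@H]2[C@H]3C(=O)C=C(C)[C@@H]2[C@@]13C | intermediate
13 | angelic acid, (2Z)-2-methylbut-2-enoic acid | C/C=C(/C)C(=O)O | starting material
14 | (4R,5S,7S,8R,10R,11R)-7-hydroxy-1,9-dioxolongipin-2-en-8-yl (2Z)-2-methylbut-2-enoate | C/C=C(/C)C(=O)O[C@@H]1[C@@H](O)C(C)(C)[C@@H]2[C@H]3C(=O)C=C(C)[C@@H]2[C@@]3(C)C1=O | intermediate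
15 | (4R,5S,7S,8R,9S,10R,11R)-7,9-dihydroxy-1-oxolongipin-2-en-8-yl (2Z)-2-methylbut-2-enoate | C/C=C(/C)C(=O)O[C@@H]1[C@@H](O)C(C)(C)[C@@H]2[C@H]3C(=O)C=C(C)[C@@H]2[C@@]3(C)[C@@H]1O | intermediate
16 | 3-methylbutanoic (isovaleric) anhydride | CC(C)CC(=O)OC(=O)CC(C)C | starting material
17 | CNP0151972.1, (4R,5S,7S,8R,9S,10R,11R)-8-angeloyloxy-7-hydroxy-9-(3-methylbutanoyloxy)longipin-2-en-1-one | C/C=C(/C)C(=O)O[C@@H]1[C@@H](O)C(C)(C)[C@@H]2[C@H]3C(=O)C=C(C)[C@@H]2[C@@]3(C)[C@@H]1OC(=O)CC(C)C | target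

**Totals and risks**
Total steps: 10. Longest linear sequence: 10 steps (1 → 17); 4, 13 and 16 enter as purchased reagents.

Steps most likely to fail:

Step 7 (oxidative enolate coupling to the cyclobutane). The fallback sets out from 10 and returns at 12, replacing the radical coupling by an ionic alkylation. One equivalent of LiN(i-Pr)2 at −78 °C deprotonates the ring A methylene, and NBS gives the α'-bromo ketone (1R,4S,5S,7R)-8-bromo-4,5-epoxy-2,6,6,11-tetramethylbicyclo[5.4.0]undec-10-ene-3,9-dione F1. LiN(SiMe3)2 then forms the ring B enolate, which displaces the bromide α to the ring A ketone (4-exo-tet alkylation, α-bromo ketone as enolonium equivalent) to give 12.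

Step 4 (one-pot ketyl fragmentation and carbonylation). The fallback sets out from 6 and returns at 8 in two separate operations. HBr in AcOH at 0 °C opens the cyclopropane by homoconjugate addition to the tertiary bromide (4S,5R)-5-(2-bromopropan-2-yl)-3-methyl-4-(3-oxobutan-2-yl)cyclohex-2-en-1-one F2. Radical formylation of F2 with CO (80 atm), Bu3SnH and AIBN then gives 8.

Step 10 (regioselective acylation of O-9 in the presence of O-7). The fallback sets out from 15 and returns at 17, using a protecting group in case the C-7 hydroxyl proves the more reactive one. TESOTf (1 equiv) and 2,6-lutidine at −78 °C give the silyl ether (4R,5S,7S,8S,9S,10R,11R)-9-hydroxy-1-oxo-7-(triethylsilyloxy)longipin-2-en-8-yl (2Z)-2-methylbut-2-enoate F3. Isovaleric anhydride with DMAP at 23 °C then acylates the only free hydroxyl to give (4R,5S,7S,8S,9S,10R,11R)-9-(3-methylbutanoyloxy)-1-oxo-7-(triethylsilyloxy)longipin-2-en-8-yl (2Z)-2-methylbut-2-enoate F4. HF·pyridine in THF at 0 °C removes the silyl group and gives 17.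

**Further compounds**
F1 | step 7 | (1R,4S,5S,7R)-8-bromo-4,5-epoxy-2,6,6,11-tetramethylbicyclo[5.4.0]undec-10-ene-3,9-dione | O=C1[C@H]3O[C@H]3C(C)(C)[C@@H]2C(Br)C(=O)C=C(C)[C@@H]2C1C
F2 | step 4 | (4S,5R)-5-(2-bromopropan-2-yl)-3-methyl-4-(3-oxobutan-2-yl)cyclohex-2-en-1-one | CC(C)(Br)[C@@H]1CC(=O)C=C(C)[C@H]1C(C)C(C)=O
F3 | step 10 | (4R,5S,7S,8S,9S,10R,11R)-9-hydroxy-1-oxo-7-(triethylsilyloxy)longipin-2-en-8-yl (2Z)-2-methylbut-2-enoate | C/C=C(/C)C(=O)O[C@@H]1[C@@H](O[Si](CC)(CC)CC)C(C)(C)[C@@H]2[C@H]3C(=O)C=C(C)[C@@H]2[C@@]3(C)[C@@H]1O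
F4 | step 10 | (4R,5S,7S,8S,9S,10R,11R)-9-(3-methylbutanoyloxy)-1-oxo-7-(triethylsilyloxy)longipin-2-en-8-yl (2Z)-2-methylbut-2-enoate | C/C=C(/C)C(=O)O[C@@H]1[C@@H](O[Si](CC)(CC)CC)C(C)(C)[C@@H]2[C@H]3C(=O)C=C(C)[C@@H]2[C@@]3(C)[C@@H]1OC(=O)CC(C)C
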